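The data were computed for an exercise; the scatter is artificial.

Maple made 20% of target in 4.00 h, faster than alder's 20% in 3.00 d, yet maple flattens near 28%.

| setting | alder | maple | beta | gamma | zeta | epsilon |
|---|---|---|---|---|---|---|
| substrate | 0.26 M | 0.26 M | 0.26 M | 0.26 M | 0.26 M | 0.26 M |
| free catalyst | 0.049 mol% | 0.11 mol% | 0.073 mol% | 0.073 mol% | 0.073 mol% | 0.073 mol% |
| temperature | −30 °C | −8 °C | −40 °C | 0 °C | −35 °C | −20 °C |
| remark | run made earlier | run made earlier |  |  |  |  |
| time |  |  | 2.0 d | 2.0 d | 2.0 d | 2.0 d |

alder run (percent of the substrate charged)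

| time / d | target / % |
|---|---|
| 0.250 | 7 |
| 0.417 | 3 |
| 0.625 | 7 |
| 1.25 | 13 |
| 2.08 | 15 |
| 3.00 | 20 |

maple run (percent of the substrate charged)

| time / h | target / % |
|---|---|
| 4.00 | 20 |
| 8.00 | 25 |
| 15.0 | 25 |
| 20.0 | 27 |
| 30.0 | 28 |

(readings scatter by 2 percentage points)

- the flasks put in order of amount of target, in percent of the substrate charged, best first, at 2.0 d (beta / gamma / zeta / epsilon)
- the same order at 10 h (beta / gamma / zeta / epsilon)
- the amount of target, in percent of the substrate charged of the flask you put first, at 2.0 d
- the amount of target, in percent of the substrate charged of the flask you put last, at 2.0 d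

- candidate steps: substrate -> side product; 2 free catalyst -> spent catalyst; substrate + free catalyst -> free catalyst + target

1. **In the flasks.** Substrate is taken to have two exits: target over free catalyst, and side product without it.

2. **Closed form.** With both exits first-order in substrate and free catalyst steady, integration gives a constant ρ = c(target)/c(side product). Target is then ρ/(1+ρ) of the substrate consumed.

3. **Reading ρ.** Taking maple's whole charge as consumed by 30.0 h, its reading gives 0.389. Scaled to the asked loading, this is the split ratio at −8 °C, 0.258 (selectivity factor), with a ceiling of 20.5%.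

4. **Temperature.** At alder's loading, maple's ratio gives a ceiling of 14.8%. Alder read 20% and was still climbing, so cooling appears to raise ρ.

5. **On return.** By this reckoning gamma, warmer than maple, ends below 20.5%. Beta and zeta should still hold substrate.

6. **Do not touch.** Leave each bath as set: the questions are asked of these temperatures.

7. **Forecast.** It gives epsilon > gamma > zeta > beta at 2.0 d and gamma > epsilon > zeta > beta at 10 h, with 30% first and 5.3% last: “I treat substrate loss as dominant”. The reckoning above gives a ceiling, not these numbers.

8. **Result.** The flasks give epsilon > gamma > zeta > beta at 2.0 d and gamma > epsilon > zeta > beta at 10 h, with 28.4% first and 10.2% last, so the forecast held within its margins. Gamma stands at 19.0%, below the ceiling.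

    substrate → side product (k = 3.20 × 10⁻⁴ min⁻¹, Ea = 86.0 kJ mol⁻¹)
    2 free catalyst → spent catalyst (k = 3.50 L mol⁻¹ min⁻¹, Ea = 47.0 kJ mol⁻¹)
    substrate + free catalyst → free catalyst + target (k = 2.10 L mol⁻¹ min⁻¹, Ea = 52.0 kJ mol⁻¹)
    (constants at −20 °C)

In epsilon, at the charge, substrate's half-life is 1.2 d by making target and 1.5 d by loss, a starting ratio of 1.25. By 2.00 d free catalyst stands at 20.7% of its charge, and the ratio over the run is 0.608, above 0.258.

For the flask like beta kept at −15 °C, interpolating ln ρ between these two gives 0.426, a share of 29.9%. With 7.14% substrate left, that share predicts 27.8% target; the computed flask holds 27.9%.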